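The side chain is numbered from the benzylic C1 to C15, and the ring is C7–C11. The route rests on the C6–C7 disconnection: the C5 ketone lies γ,δ to the ring bond C8–C9, so C5(=O)–C6H2–C7 is read as the footprint of a Claisen rearrangement. Acid 9 (arene, C1–C5) and cyclopentenol 17 (C7–C12) are tied together through an ester at the C9 oxygen, and methylenation supplies C6. The [3,3] shift of allyl vinyl ether 19 then forms C6–C7, creates quaternary C7 beside quaternary C11 by chirality transfer from C9, and turns the tether oxygen into the C5 carbonyl. The C8=C9 alkene left behind is then saturated.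

Key step: step 15

Remark: the target is read as having a Z side-chain alkene (C1 and C4 cis), an E enone and cis ring methyl groups (C7 R, C11 R); compounds 1, 4, 10 and 24 are taken as commercial.

Step 1
Reactants: 1 4-methoxy-2-methylphenol
Product: 2 2-bromo-4-methoxy-6-methylphenol
Conditions: Br2 (1.0 equiv), CH2Cl2, 0 °C
Reagents that add atoms: bromine, BrBr
Why: Electrophilic aromatic bromination, in which the hydroxyl group directs to its only free ortho position, para being blocked by the methoxy group.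

Step 2
Reactants: 2 2-bromo-4-methoxy-6-methylphenol
Product: 3 1-bromo-2,5-dimethoxy-3-methylbenzene
Conditions: MeI, K2CO3, acetone, reflux
Reagents that add atoms: iodomethane, IC
Why: Williamson ether synthesis on the phenoxide, with the aryl bromide untouched.

Step 3
Reactants: 4 4-methyl-5,6-dihydro-2H-pyran-2-one
Product: 5 (Z)-3-methylpent-2-ene-1,5-diol
Conditions: i-Bu2AlH (3 equiv), CH2Cl2, −78 → 0 °C; Rochelle salt work-up
Reagents that add atoms: none
Why: Hydride 1,2-reduction of the unsaturated lactone to the diol, whose Z geometry (C1 and C4 cis) is inherited from the ring.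

Step 4
Reactants: 5 (Z)-3-methylpent-2-ene-1,5-diol
Product: 6 (Z)-5-chloro-3-methylpent-3-en-1-ol
Conditions: N-chlorosuccinimide, Me2S, CH2Cl2, −20 → 0 °C
Reagents that add atoms: N-chlorosuccinimide, O=C1CCC(=O)N1Cl
Why: Corey–Kim chlorination converts only the allylic hydroxyl, by SN2 displacement of the alkoxysulfonium ion without allylic shift, so the Z alkene is kept.

Step 5
Reactants: 3 1-bromo-2,5-dimethoxy-3-methylbenzene; 6 (Z)-5-chloro-3-methylpent-3-en-1-ol
Product: 8 (Z)-5-(2,5-dimethoxy-3-methylphenyl)-3-methylpent-3-en-1-ol, via aryl Grignard reagent 7 (not isolated)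
Conditions: 3, Mg, THF, 45 °C; then 6 (as its chloromagnesium alkoxide, from MeMgCl, 1.0 equiv), Li2CuCl4 (3 mol %), THF, −40 → 0 °C
Reagents that add atoms: none
Why: Kochi-type copper-catalysed Grignard cross-coupling at the primary allylic chloride, which should be α-selective and retain the alkene geometry while the hydroxyl is masked as its magnesium alkoxide.

Step 6
Reactants: 8 (Z)-5-(2,5-dimethoxy-3-methylphenyl)-3-methylpent-3-en-1-ol
Product: 9 (Z)-5-(2,5-dimethoxy-3-methylphenyl)-3-methylpent-3-enoic acid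
Conditions: TEMPO (10 mol %), PhI(OAc)2 (2.2 equiv), MeCN/H2O, rt
Reagents that add atoms: water, O
Why: Oxoammonium (TEMPO/PhI(OAc)2) oxidation of the primary alcohol through the aldehyde hydrate to the acid under non-basic conditions that should leave the β,γ-alkene in place.

Step 7
Reactants: 10 2,3-dimethylcyclopent-2-en-1-one
Product: 11 (1S)-2,3-dimethylcyclopent-2-en-1-ol
Conditions: (R)-2-methyl-CBS-oxazaborolidine (10 mol %), BH3·SMe2, THF, −20 °C
Reagents that add atoms: none
Why: Corey–Bakshi–Shibata reduction, in which the methyl-substituted alkenyl arm acts as the large group so that the (R)-catalyst should deliver hydride to give the (S)-carbinol.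

Step 8
Reactants: 11 (1S)-2,3-dimethylcyclopent-2-en-1-ol
Product: 12 tributyl({[(1S)-2,3-dimethylcyclopent-2-en-1-yl]oxy}methyl)stannane
Conditions: KH, THF, 0 °C; then Bu3SnCH2I, rt
Reagents that add atoms: tributyl(iodomethyl)stannane, CCCC[Sn](CCCC)(CCCC)CI
Why: Williamson etherification of the potassium alkoxide with the iodomethylstannane, which does not involve the carbinol centre.

Step 9
Reactants: 12 tributyl({[(1S)-2,3-dimethylcyclopent-2-en-1-yl]oxy}methyl)stannane
Product: 14 [(1R)-1,2-dimethylcyclopent-2-en-1-yl]methanol, via lithiomethyl ether 13 (not isolated)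
Conditions: n-BuLi, THF, −78 → −20 °C
Reagents that add atoms: none
Why: Tin–lithium exchange followed by [2,3]-Wittig–Still rearrangement, which delivers the CH2O unit suprafacially to the alkene terminus C11 on the face of the breaking C–O bond, so the (S)-carbinol centre is relayed into the (R)-quaternary centre.

Step 10
Reactants: 14 [(1R)-1,2-dimethylcyclopent-2-en-1-yl]methanol
Product: 15 tert-butyl{[(1R)-1,2-dimethylcyclopent-2-en-1-yl]methoxy}dimethylsilane
Conditions: TBSCl, imidazole, DMF, rt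
Reagents that add atoms: tert-butyldimethylsilyl chloride, CC(C)(C)[Si](C)(C)Cl
Why: Standard silylation of the primary alcohol.

Step 11
Reactants: 15 tert-butyl{[(1R)-1,2-dimethylcyclopent-2-en-1-yl]methoxy}dimethylsilane
Product: 16 (4R)-4-({[tert-butyl(dimethyl)silyl]oxy}methyl)-3,4-dimethylcyclopent-2-en-1-one
Conditions: CrO3, 3,5-dimethylpyrazole, CH2Cl2, −20 °C
Reagents that add atoms: chromium trioxide, O=[Cr](=O)=O
Why: Chromium trioxide–3,5-dimethylpyrazole allylic oxidation of the only ring allylic methylene (C9) to the conjugated enone, C11 carrying no hydrogen and staying untouched.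

Step 12
Reactants: 16 (4R)-4-({[tert-butyl(dimethyl)silyl]oxy}methyl)-3,4-dimethylcyclopent-2-en-1-one
Product: 17 (1S,4R)-4-({[tert-butyl(dimethyl)silyl]oxy}methyl)-3,4-dimethylcyclopent-2-en-1-ol (OH and CH2OSi cis)
Conditions: (R)-2-methyl-CBS-oxazaborolidine (10 mol %), BH3·SMe2, THF, −30 °C
Reagents that add atoms: none
Why: Corey–Bakshi–Shibata reduction with the alkenyl arm as large group should give the (S)-carbinol, reinforced by hydride approach anti to the silyloxymethyl group, so OH and CH2OSi end up cis, and the alcohol from any minor enantiomer of 16 is the trans diastereomer, removable by chromatography.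

Step 13
Reactants: 9 (Z)-5-(2,5-dimethoxy-3-methylphenyl)-3-methylpent-3-enoic acid; 17 (1S,4R)-4-({[tert-butyl(dimethyl)silyl]oxy}methyl)-3,4-dimethylcyclopent-2-en-1-ol
Product: 18 (1S,4R)-4-({[tert-butyl(dimethyl)silyl]oxy}methyl)-3,4-dimethylcyclopent-2-en-1-yl (Z)-5-(2,5-dimethoxy-3-methylphenyl)-3-methylpent-3-enoate
Conditions: EDC·HCl, DMAP (10 mol %), CH2Cl2, 0 °C → rt
Reagents that add atoms: none
Why: Carbodiimide (Steglich-type) esterification with retention at the carbinol carbon.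

Step 14
Reactants: 18 (1S,4R)-4-({[tert-butyl(dimethyl)silyl]oxy}methyl)-3,4-dimethylcyclopent-2-en-1-yl (Z)-5-(2,5-dimethoxy-3-methylphenyl)-3-methylpent-3-enoate
Product: 19 tert-butyl{[(1R,4S)-4-{[(Z)-6-(2,5-dimethoxy-3-methylphenyl)-4-methylhexa-1,4-dien-2-yl]oxy}-1,2-dimethylcyclopent-2-en-1-yl]methoxy}dimethylsilane (allyl vinyl ether)
Conditions: Cp2TiMe2, toluene, 65 °C, dark; filtration through basic alumina
Reagents that add atoms: dimethyltitanocene, C[Ti](C)(C1C=CC=C1)C1C=CC=C1
Why: Petasis methylenation, in which the titanium methylidene from Cp2TiMe2 converts the ester carbonyl into the enol ether under neutral, non-Lewis-acidic conditions, so the allylic C–O bond is not ionised.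

Step 15
Reactants: 19 tert-butyl{[(1R,4S)-4-{[(Z)-6-(2,5-dimethoxy-3-methylphenyl)-4-methylhexa-1,4-dien-2-yl]oxy}-1,2-dimethylcyclopent-2-en-1-yl]methoxy}dimethylsilane
Product: 20 (Z)-1-[(1S,5R)-5-({[tert-butyl(dimethyl)silyl]oxy}methyl)-1,5-dimethylcyclopent-2-en-1-yl]-6-(2,5-dimethoxy-3-methylphenyl)-4-methylhex-4-en-2-one
Conditions: toluene, i-Pr2NEt (trace), 130 °C, sealed tube
Reagents that add atoms: none
Why: Concerted suprafacial [3,3]-sigmatropic (Claisen) shift of the allyl vinyl ether: C6 bonds to C7 while the C9–O bond breaks, the π bond moves to C8=C9 and the ether oxygen becomes the C5 carbonyl. The closest known reaction type is the Claisen rearrangement of allyl vinyl ethers made by titanium methylenation of allylic esters, including cases that build quaternary carbons on cycloalkenyl systems. No ring is closed; the only cyclic array is the six-membered transition state, boat-like because the allyl unit lies in the five-membered ring. The new stereocentre C7 is controlled by the C9 carbinol centre through 1,3-chirality transfer: C6 arrives on the ring face that carried the oxygen, cis to the CH2OSi group on C11, which gives the cis-dimethyl array. The step needs the [3,3] path to beat elimination and [1,3] ionisation; the amine trace, base-washed glass and absence of Lewis acids suppress ionisation, and regiochemistry is fixed because the vinyl terminus is the unsubstituted CH2 from the methylenation.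

Step 16
Reactants: 20 (Z)-1-[(1S,5R)-5-({[tert-butyl(dimethyl)silyl]oxy}methyl)-1,5-dimethylcyclopent-2-en-1-yl]-6-(2,5-dimethoxy-3-methylphenyl)-4-methylhex-4-en-2-one
Product: 21 (Z)-1-[(1R,2R)-2-({[tert-butyl(dimethyl)silyl]oxy}methyl)-1,2-dimethylcyclopentyl]-6-(2,5-dimethoxy-3-methylphenyl)-4-methylhex-4-en-2-one
Conditions: KO2CN=NCO2K, AcOH, MeOH/CH2Cl2, rt
Reagents that add atoms: none
Why: Diimide reduction, whose concerted syn transfer of H2 discriminates strongly in favour of the strained cis-disubstituted ring alkene over the acyclic trisubstituted alkene and does not touch the ketone.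

Step 17
Reactants: 21 (Z)-1-[(1R,2R)-2-({[tert-butyl(dimethyl)silyl]oxy}methyl)-1,2-dimethylcyclopentyl]-6-(2,5-dimethoxy-3-methylphenyl)-4-methylhex-4-en-2-one
Product: 22 (Z)-6-(2,5-dimethoxy-3-methylphenyl)-1-[(1R,2R)-2-(hydroxymethyl)-1,2-dimethylcyclopentyl]-4-methylhex-4-en-2-one
Conditions: HF·pyridine, pyridine, THF, 0 °C → rt
Reagents that add atoms: none
Why: Fluoride cleavage of the primary silyl ether under buffered, non-basic conditions that should spare the β,γ-unsaturated ketone (the product may rest as its cyclic hemiketal).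

Step 18
Reactants: 22 (Z)-6-(2,5-dimethoxy-3-methylphenyl)-1-[(1R,2R)-2-(hydroxymethyl)-1,2-dimethylcyclopentyl]-4-methylhex-4-en-2-one
Product: 23 (1R,2R)-2-[(Z)-6-(2,5-dimethoxy-3-methylphenyl)-4-methyl-2-oxohex-4-en-1-yl]-1,2-dimethylcyclopentane-1-carbaldehyde
Conditions: Dess–Martin periodinane, NaHCO3, CH2Cl2, rt
Reagents that add atoms: none
Why: Dess–Martin oxidation of the primary alcohol, drained from the hemiketal equilibrium, to the aldehyde under buffered neutral conditions.

Step 19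
Reactants: 24 2-methylbut-3-yn-2-ol
Product: 26 (E)-4-iodo-2-methylbut-3-en-2-ol, via E-vinylstannane 25 (not isolated)
Conditions: Bu3SnH, PdCl2(PPh3)2 (2 mol %), THF, 0 °C; then I2, CH2Cl2, 0 °C
Reagents that add atoms: iodine, [I][I]
Why: Palladium-catalysed syn hydrostannation should place tin at the terminal carbon away from the tertiary carbinol, and iododestannylation with retention then gives the E-vinyl iodide.

Step 20
Reactants: 23 (1R,2R)-2-[(Z)-6-(2,5-dimethoxy-3-methylphenyl)-4-methyl-2-oxohex-4-en-1-yl]-1,2-dimethylcyclopentane-1-carbaldehyde; 26 (E)-4-iodo-2-methylbut-3-en-2-ol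
Product: 27 (Z)-1-{(1R,2R)-2-[(E)-1,4-dihydroxy-4-methylpent-2-en-1-yl]-1,2-dimethylcyclopentyl}-6-(2,5-dimethoxy-3-methylphenyl)-4-methylhex-4-en-2-one (both carbinol epimers)
Conditions: CrCl2 (6 equiv), NiCl2 (2 mol %), DMSO/THF, rt
Reagents that add atoms: none
Why: Nozaki–Hiyama–Kishi coupling, in which the alkenylchromium species adds to the aldehyde and not to the ketone, tolerates the free hydroxyl and retains the E geometry, both C12 epimers being carried on.

Step 21
Reactants: 27 (Z)-1-{(1R,2R)-2-[(E)-1,4-dihydroxy-4-methylpent-2-en-1-yl]-1,2-dimethylcyclopentyl}-6-(2,5-dimethoxy-3-methylphenyl)-4-methylhex-4-en-2-one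
Product: 28 (E)-1-{(1R,2R)-2-[(Z)-6-(2,5-dimethoxy-3-methylphenyl)-4-methyl-2-oxohex-4-en-1-yl]-1,2-dimethylcyclopentyl}-4-hydroxy-4-methylpent-2-en-1-one
Conditions: Dess–Martin periodinane, NaHCO3, CH2Cl2, 0 °C → rt
Reagents that add atoms: none
Why: Dess–Martin oxidation of the allylic alcohol to the E-enone, which removes the C12 stereocentre while the tertiary alcohol cannot be oxidised.

Step 22
Reactants: 28 (E)-1-{(1R,2R)-2-[(Z)-6-(2,5-dimethoxy-3-methylphenyl)-4-methyl-2-oxohex-4-en-1-yl]-1,2-dimethylcyclopentyl}-4-hydroxy-4-methylpent-2-en-1-one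
Product: 30 (E)-1-{(1R,2R)-2-[(Z)-6-(2,5-dihydroxy-3-methylphenyl)-4-methyl-2-oxohex-4-en-1-yl]-1,2-dimethylcyclopentyl}-4-hydroxy-4-methylpent-2-en-1-one (CNP0212540.1), via quinone 29 (not isolated)
Conditions: (NH4)2Ce(NO3)6, MeCN/H2O, 0 °C; then aq. Na2S2O4, EtOAc, rt
Reagents that add atoms: water, O
Why: Oxidative demethylation of the hydroquinone dimethyl ether by (NH4)2Ce(NO3)6 to the quinone, then dithionite reduction to the hydroquinone, conditions under which ketones, alkenes and the tertiary alcohol should be unaffected.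

Compound list
1 | 4-methoxy-2-methylphenol | Cc1cc(OC)ccc1O | starting material
2 | 2-bromo-4-methoxy-6-methylphenol | Cc1cc(OC)cc(Br)c1O | intermediate
3 | 1-bromo-2,5-dimethoxy-3-methylbenzene | COc1cc(C)c(OC)c(Br)c1 | intermediate
4 | 4-methyl-5,6-dihydro-2H-pyran-2-one | CC1=CC(=O)OCC1 | starting material
5 | (Z)-3-methylpent-2-ene-1,5-diol | C/C(=C/CO)CCO | intermediate
6 | (Z)-5-chloro-3-methylpent-3-en-1-ol | C/C(=C/CCl)CCO | intermediate
7 | (2,5-dimethoxy-3-methylphenyl)magnesium bromide | COc1cc(C)c(OC)c([Mg]Br)c1 | intermediate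
8 | (Z)-5-(2,5-dimethoxy-3-methylphenyl)-3-methylpent-3-en-1-ol | C/C(=C/Cc1cc(OC)cc(C)c1OC)CCO | intermediate
9 | (Z)-5-(2,5-dimethoxy-3-methylphenyl)-3-methylpent-3-enoic acid | C/C(=C/Cc1cc(OC)cc(C)c1OC)CC(=O)O | intermediate
10 | 2,3-dimethylcyclopent-2-en-1-one | CC1=C(C)C(=O)CC1 | starting material
11 | (1S)-2,3-dimethylcyclopent-2-en-1-ol | CC1=C(C)[C@@H](O)CC1 | intermediate
12 | tributyl({[(1S)-2,3-dimethylcyclopent-2-en-1-yl]oxy}methyl)stannane | CC1=C(C)[C@@H](OC[Sn](CCCC)(CCCC)CCCC)CC1 | intermediate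
13 | ({[(1S)-2,3-dimethylcyclopent-2-en-1-yl]oxy}methyl)lithium | CC1=C(C)[C@@H](OC[Li])CC1 | intermediate
14 | [(1R)-1,2-dimethylcyclopent-2-en-1-yl]methanol | C[C@@]1(CO)CCC=C1C | intermediate
15 | tert-butyl{[(1R)-1,2-dimethylcyclopent-2-en-1-yl]methoxy}dimethylsilane | C[C@@]1(CO[Si](C)(C)C(C)(C)C)CCC=C1C | intermediate
16 | (4R)-4-({[tert-butyl(dimethyl)silyl]oxy}methyl)-3,4-dimethylcyclopent-2-en-1-one | C[C@@]1(CO[Si](C)(C)C(C)(C)C)CC(=O)C=C1C | intermediate
17 | (1S,4R)-4-({[tert-butyl(dimethyl)silyl]oxy}methyl)-3,4-dimethylcyclopent-2-en-1-ol | C[C@@]1(CO[Si](C)(C)C(C)(C)C)C[C@H](O)C=C1C | intermediate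
18 | (1S,4R)-4-({[tert-butyl(dimethyl)silyl]oxy}methyl)-3,4-dimethylcyclopent-2-en-1-yl (Z)-5-(2,5-dimethoxy-3-methylphenyl)-3-methylpent-3-enoate | C/C(=C/Cc1cc(OC)cc(C)c1OC)CC(=O)O[C@H]2C[C@@](C)(CO[Si](C)(C)C(C)(C)C)C(C)=C2 | intermediate
19 | tert-butyl{[(1R,4S)-4-{[(Z)-6-(2,5-dimethoxy-3-methylphenyl)-4-methylhexa-1,4-dien-2-yl]oxy}-1,2-dimethylcyclopent-2-en-1-yl]methoxy}dimethylsilane | C/C(=C/Cc1cc(OC)cc(C)c1OC)CC(=C)O[C@H]2C[C@@](C)(CO[Si](C)(C)C(C)(C)C)C(C)=C2 | intermediate
20 | (Z)-1-[(1S,5R)-5-({[tert-butyl(dimethyl)silyl]oxy}methyl)-1,5-dimethylcyclopent-2-en-1-yl]-6-(2,5-dimethoxy-3-methylphenyl)-4-methylhex-4-en-2-one | C/C(=C/Cc1cc(OC)cc(C)c1OC)CC(=O)C[C@@]2(C)C=CC[C@@]2(C)CO[Si](C)(C)C(C)(C)C | intermediate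
21 | (Z)-1-[(1R,2R)-2-({[tert-butyl(dimethyl)silyl]oxy}methyl)-1,2-dimethylcyclopentyl]-6-(2,5-dimethoxy-3-methylphenyl)-4-methylhex-4-en-2-one | C/C(=C/Cc1cc(OC)cc(C)c1OC)CC(=O)C[C@@]2(C)CCC[C@@]2(C)CO[Si](C)(C)C(C)(C)C | intermediate
22 | (Z)-6-(2,5-dimethoxy-3-methylphenyl)-1-[(1R,2R)-2-(hydroxymethyl)-1,2-dimethylcyclopentyl]-4-methylhex-4-en-2-one | C/C(=C/Cc1cc(OC)cc(C)c1OC)CC(=O)C[C@@]2(C)CCC[C@@]2(C)CO | intermediate
23 | (1R,2R)-2-[(Z)-6-(2,5-dimethoxy-3-methylphenyl)-4-methyl-2-oxohex-4-en-1-yl]-1,2-dimethylcyclopentane-1-carbaldehyde | C/C(=C/Cc1cc(OC)cc(C)c1OC)CC(=O)C[C@@]2(C)CCC[C@@]2(C)C=O | intermediate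
24 | 2-methylbut-3-yn-2-ol | CC(C)(O)C#C | starting material
25 | (E)-2-methyl-4-(tributylstannyl)but-3-en-2-ol | CCCC[Sn](CCCC)(CCCC)/C=C/C(C)(C)O | intermediate
26 | (E)-4-iodo-2-methylbut-3-en-2-ol | CC(C)(O)/C=C/I | intermediate
27 | (Z)-1-{(1R,2R)-2-[(E)-1,4-dihydroxy-4-methylpent-2-en-1-yl]-1,2-dimethylcyclopentyl}-6-(2,5-dimethoxy-3-methylphenyl)-4-methylhex-4-en-2-one | C/C(=C/Cc1cc(OC)cc(C)c1OC)CC(=O)C[C@@]2(C)CCC[C@@]2(C)C(O)/C=C/C(C)(C)O | intermediate
28 | (E)-1-{(1R,2R)-2-[(Z)-6-(2,5-dimethoxy-3-methylphenyl)-4-methyl-2-oxohex-4-en-1-yl]-1,2-dimethylcyclopentyl}-4-hydroxy-4-methylpent-2-en-1-one | C/C(=C/Cc1cc(OC)cc(C)c1OC)CC(=O)C[C@@]2(C)CCC[C@@]2(C)C(=O)/C=C/C(C)(C)O | intermediate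
29 | 2-[(Z)-6-{(1R,2R)-2-[(E)-4-hydroxy-4-methylpent-2-enoyl]-1,2-dimethylcyclopentyl}-3-methyl-5-oxohex-2-en-1-yl]-6-methylcyclohexa-2,5-diene-1,4-dione | C/C(=C/CC1=CC(=O)C=C(C)C1=O)CC(=O)C[C@@]2(C)CCC[C@@]2(C)C(=O)/C=C/C(C)(C)O | intermediate
30 | (E)-1-{(1R,2R)-2-[(Z)-6-(2,5-dihydroxy-3-methylphenyl)-4-methyl-2-oxohex-4-en-1-yl]-1,2-dimethylcyclopentyl}-4-hydroxy-4-methylpent-2-en-1-one | C/C(=C/Cc1cc(O)cc(C)c1O)CC(=O)C[C@@]1(C)CCC[C@@]1(C)C(=O)/C=C/C(C)(C)O | target

Total step count: 22. Longest linear sequence: 15 steps (10 → 30; steps 7–18 and 20–22).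

Steps most likely to fail

Step 15. The [3,3] shift has to build C7 next to the quaternary C11 on the ring face that carries the silyloxymethyl group. Thermal elimination of the enol ether, or ionisation of the allylic C9–O bond with [1,3] recombination, may outrun it. The fallback is an anion-accelerated Carroll rearrangement that sets out from 9 and 17 and comes back at 20. Acid 9 is condensed with Meldrum's acid (DCC, DMAP, CH2Cl2) to the acyl Meldrum's acid F1. Heating F1 with 17 in toluene at 80 °C gives the β-keto ester F2. Its dianion (LDA, 2.2 equiv, THF, −78 °C → reflux) rearranges with the same suprafacial transfer from C9 to the β-keto acid F3, which loses CO2 on gentle warming during acidic work-up to give 20.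

Step 9. The α-alkoxymethyl anion may undergo [1,2]-shift, or close only slowly onto the tetrasubstituted alkene terminus, so that the quaternary centre is not formed cleanly. The fallback is a Büchi-type [2,3] rearrangement that sets out from 11 and comes back at 14. Heating 11 with Me2NCH(OMe)2 in xylene at 140 °C transfers a carbamoyl carbon suprafacially to C11 and gives the amide F4, which is reduced to 14 with LiH2NBH3 in THF.

Step 20. Addition to the aldehyde flanked by two quaternary carbons may be slow, so that reduction, pinacol coupling or aldol reaction with the C5 ketone competes. The fallback is an alkenylzinc addition that sets out from 23 and comes back at 27. Commercial trimethyl[(2-methylbut-3-yn-2-yl)oxy]silane F5 is hydrozirconated with Cp2Zr(H)Cl in CH2Cl2 to the E-alkenylzirconocene chloride F6. Transmetalation with Me2Zn at −60 °C and addition to 23 at 0 °C, where the alkenylzinc species should react with the aldehyde only, gives the silyl ether F7. F7 is desilylated with K2CO3 in MeOH to 27.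

Further compounds
F1 | step 15 | 5-[(Z)-5-(2,5-dimethoxy-3-methylphenyl)-1-hydroxy-3-methylpent-3-en-1-ylidene]-2,2-dimethyl-1,3-dioxane-4,6-dione | C/C(=C/Cc1cc(OC)cc(C)c1OC)CC(O)=C2C(=O)OC(C)(C)OC2=O
F2 | step 15 | (1S,4R)-4-({[tert-butyl(dimethyl)silyl]oxy}methyl)-3,4-dimethylcyclopent-2-en-1-yl (Z)-7-(2,5-dimethoxy-3-methylphenyl)-5-methyl-3-oxohept-5-enoate | C/C(=C/Cc1cc(OC)cc(C)c1OC)CC(=O)CC(=O)O[C@H]2C[C@@](C)(CO[Si](C)(C)C(C)(C)C)C(C)=C2
F3 | step 15 | (Z)-2-[(1R,5R)-5-({[tert-butyl(dimethyl)silyl]oxy}methyl)-1,5-dimethylcyclopent-2-en-1-yl]-7-(2,5-dimethoxy-3-methylphenyl)-5-methyl-3-oxohept-5-enoic acid | C/C(=C/Cc1cc(OC)cc(C)c1OC)CC(=O)C(C(=O)O)[C@@]2(C)C=CC[C@@]2(C)CO[Si](C)(C)C(C)(C)C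
F4 | step 9 | (1R)-N,N,1,2-tetramethylcyclopent-2-ene-1-carboxamide | C[C@@]1(C(=O)N(C)C)CCC=C1C
F5 | step 20 | trimethyl[(2-methylbut-3-yn-2-yl)oxy]silane | C#CC(C)(C)O[Si](C)(C)C
F6 | step 20 | chloro[(E)-3-methyl-3-(trimethylsilyloxy)but-1-en-1-yl]zirconocene | Cl[Zr](/C=C/C(C)(C)O[Si](C)(C)C)(C1C=CC=C1)C1C=CC=C1
F7 | step 20 | (Z)-6-(2,5-dimethoxy-3-methylphenyl)-1-{(1R,2R)-2-[(E)-1-hydroxy-4-methyl-4-(trimethylsilyloxy)pent-2-en-1-yl]-1,2-dimethylcyclopentyl}-4-methylhex-4-en-2-one | C/C(=C/Cc1cc(OC)cc(C)c1OC)CC(=O)C[C@@]2(C)CCC[C@@]2(C)C(O)/C=C/C(C)(C)O[Si](C)(C)C
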